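**Retrosynthetic overview**

1. The target should come from a cyclohexene triol that carries the enal as a dienyl ethyl ether. Hydrolysis and conjugation create the ring CH and the Z enal last; before that, a periodate/borohydride sequence trims a 1,2-diol arm to the CH2OH group.
2. The cyclohexene is cut at two ring bonds, CH2–CH2 and quaternary C–C(OH)CH3, by a boron-tethered intramolecular Diels–Alder reaction of an acyclic Z-trienol with an isopropenylboronic ester. This one event sets the quaternary carbon and the tertiary carbinol carbon.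
3. Enabling feature: on the ring, the OH of the C(OH)CH3 carbon and the CH2OH on the neighbouring quaternary carbon are cis (a 1,3-diol). One boron atom can therefore stand in for the tertiary oxygen while being held by the CH2–O oxygen; the ring's CH2–C(CH3)(OH) unit becomes the dienophile and the other four ring carbons (quaternary C, CH, enal-bearing C, CH2) the diene.
4. The trienol comes from a butenolide whose lactone carbonyl becomes the 2-substituted diene carbon. The butenolide is made by B-alkyl Suzuki coupling of a tetronic acid triflate with the 9-BBN adduct of a farnesal-derived tetraene; methyl (S)-glycerate supplies the only bought stereocentre, on the carbinol carbon of the tether.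
5. Ring order: butenolide first (temporary, fixes the tetrasubstituted Z alkene), then opened; cyclohexene and 1,2-oxaborolane close together in the key step; the oxaborolane is removed by oxidation.

Key step: step 12

Assumption: the target is taken in the open hydroxy-aldehyde form drawn; a lactol between the formyl group and the neighbouring CH2OH would be its ring tautomer.

Abbreviations in names: TBS = tert-butyldimethylsilyl (TBSO = its ether); homofarnesyl = (3E,7E)-4,8,12-trimethyltrideca-3,7,11-trienyl.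

**Route**

Step 1
Reactants: 1 methyl (2S)-2,3-dihydroxypropanoate
Product: 2 methyl (2S)-3-(TBSO)-2-hydroxypropanoate
Conditions: TBSCl (1.05 equiv), imidazole, CH2Cl2, 0 °C
Reagents that add atoms: tert-butyl(chloro)dimethylsilane, CC(C)(C)[Si](C)(C)Cl
Why: Silyl ether formation under steric control should take the primary hydroxyl and leave the secondary carbinol oxygen, which later becomes the tether oxygen, with its bought (S) stereocentre untouched.

Step 2
Reactants: 2 methyl (2S)-3-(TBSO)-2-hydroxypropanoate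
Product: 3 methyl (2S)-2-acetoxy-3-(TBSO)propanoate
Conditions: Ac2O, pyridine, DMAP (cat.), CH2Cl2, rt
Reagents that add atoms: acetic anhydride, CC(=O)OC(C)=O
Why: DMAP-catalysed O-acetylation attaches the two carbons that become the lactone carbonyl and its alpha carbon.

Step 3
Reactants: 3 methyl (2S)-2-acetoxy-3-(TBSO)propanoate
Product: 4 (5S)-4-hydroxy-5-(TBSO-methyl)furan-2(5H)-one
Conditions: LiN(SiMe3)2 (2.3 equiv), THF, −78 → −20 °C; cold 1 M HCl
Reagents that add atoms: none
Why: Lacey–Dieckmann cyclisation, in which the acetate enolate attacks the neighbouring methyl ester (5-exo-trig Claisen condensation) and the product is drained as the tetronate anion, should proceed at low temperature without deprotonating the stereocentre, so its configuration is kept.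

Step 4
Reactants: 4 (5S)-4-hydroxy-5-(TBSO-methyl)furan-2(5H)-one; 5 3-(TBSO)propanal
Product: 7 (5S)-4-hydroxy-5-(TBSO-methyl)-3-[3-(TBSO)propyl]furan-2(5H)-one, via alkylidene dione 6 (not isolated)
Conditions: Hantzsch ester (1.1 equiv), L-proline (10 mol%), CH2Cl2, rt
Reagents that add atoms: none
Why: Knoevenagel condensation of the vinylogous acid with 5 followed by transfer hydrogenation of the alkylidene dione by the Hantzsch ester (three-component reductive alkylation) runs under near-neutral conditions that leave the ring stereocentre alone.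

Step 5
Reactants: 7 (5S)-4-hydroxy-5-(TBSO-methyl)-3-[3-(TBSO)propyl]furan-2(5H)-one
Product: 8 (2S)-2-(TBSO-methyl)-5-oxo-4-[3-(TBSO)propyl]-2,5-dihydrofuran-3-yl trifluoromethanesulfonate
Conditions: Tf2O, i-Pr2NEt, CH2Cl2, −78 °C
Reagents that add atoms: trifluoromethanesulfonic anhydride, O=S(=O)(OS(=O)(=O)C(F)(F)F)C(F)(F)F
Why: O-sulfonylation of the vinylogous acid at low temperature gives the enol triflate needed for cross-coupling.

Step 6
Reactants: 9 (2E,6E)-farnesol
Product: 10 (2E,6E)-farnesal
Conditions: MnO2 (activated), CH2Cl2, rt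
Reagents that add atoms: none
Why: MnO2 oxidises only the allylic alcohol and keeps the E geometry.

Step 7
Reactants: 10 (2E,6E)-farnesal
Product: 11 (3E,7E)-4,8,12-trimethyltrideca-1,3,7,11-tetraene
Conditions: Ph3PCH3Br, KOt-Bu, THF, 0 °C → rt
Reagents that add atoms: methyltriphenylphosphonium bromide, C[P+](c1ccccc1)(c1ccccc1)c1ccccc1.[Br-]
Why: Wittig methylenation of the enal gives the terminal 1,3-diene without touching the trisubstituted alkenes.

Step 8
Reactants: 11 (3E,7E)-4,8,12-trimethyltrideca-1,3,7,11-tetraene; 8 (2S)-2-(TBSO-methyl)-5-oxo-4-[3-(TBSO)propyl]-2,5-dihydrofuran-3-yl trifluoromethanesulfonate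
Product: 13 (5R)-5-(TBSO-methyl)-3-[3-(TBSO)propyl]-4-homofarnesylfuran-2(5H)-one, via alkylborane 12 (not isolated)
Conditions: 9-BBN, THF, 0 °C → rt; then 8, PdCl2(dppf) (5 mol%), Ph3As, aq. K3PO4, DMF, rt
Reagents that add atoms: none
Why: 9-BBN should hydroborate only the monosubstituted terminal alkene (anti-Markovnikov), and B-alkyl Suzuki–Miyaura coupling with the enol triflate then forms the sp3–sp2 bond inside the butenolide ring, which fixes the tetrasubstituted alkene geometry, while the mild phosphate base spares the gamma stereocentre.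

Step 9
Reactants: 14 ethyl prop-1-enyl ether (E/Z mixture)
Product: 16 (Z)-2-bromo-1-ethoxyprop-1-ene, via dibromide 15 (not isolated)
Conditions: Br2, CH2Cl2, −78 °C; then i-Pr2NEt, 0 → 60 °C; distillation
Reagents that add atoms: bromine, BrBr
Why: Bromine addition to the enol ether and amine-induced loss of HBr through the alpha-bromo ether (oxocarbenium) should give the 2-bromo enol ether, whose Z isomer (Br cis to OEt) is the one that lithiates to a chelated, configurationally stable vinyllithium.

Step 10
Reactants: 16 (Z)-2-bromo-1-ethoxyprop-1-ene; 13 (5R)-5-(TBSO-methyl)-3-[3-(TBSO)propyl]-4-homofarnesylfuran-2(5H)-one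
Product: 20 (2R,3Z,6Z)-1-(TBSO)-4-[3-(TBSO)propyl]-7-ethoxy-6-methyl-5-methylidene-3-homofarnesylhepta-3,6-dien-2-ol, via vinyllithium 17 (not isolated), via lactol 18 (not isolated), via silyl carbinol 19 (not isolated)
Conditions: 16, t-BuLi (2 equiv), Et2O, −78 °C; 13, THF, −78 °C; then Me3SiCH2Li, −78 → 0 °C; then KOt-Bu, 0 °C → rt
Reagents that add atoms: (trimethylsilyl)methyllithium, [Li]C[Si](C)(C)C
Why: Halogen–lithium exchange, 1,2-addition of 17 to the lactone carbonyl (the fully substituted beta carbon blocks conjugate addition), opening of the lactolate on warming, a second 1,2-addition by Me3SiCH2Li and Peterson olefination should give the 2-substituted diene, with the tetrasubstituted Z alkene carried over from the butenolide ring and the carbinol stereocentre not involved.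

Step 11
Reactants: 21 prop-1-en-2-ylmagnesium bromide; 22 triisopropyl borate
Product: 23 diisopropyl prop-1-en-2-ylboronate
Conditions: THF–Et2O, −78 °C → rt; HCl in Et2O, 0 °C; distillation
Reagents that add atoms: none
Why: Addition of the Grignard reagent to the borate gives a borate complex that collapses to the boronic ester on anhydrous acidification.

Step 12
Reactants: 20 (2R,3Z,6Z)-1-(TBSO)-4-[3-(TBSO)propyl]-7-ethoxy-6-methyl-5-methylidene-3-homofarnesylhepta-3,6-dien-2-ol; 23 diisopropyl prop-1-en-2-ylboronate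
Product: 26 (1S,2S)-2-[(1R)-2-(TBSO)-1-hydroxyethyl]-4-[(Z)-1-ethoxyprop-1-en-2-yl]-1-methyl-3-[3-(TBSO)propyl]-2-homofarnesylcyclohex-3-en-1-ol, via mixed boronate 24 (not isolated), via oxaborolane cycloadduct 25 (not isolated)
Conditions: 23 (3 equiv), PhMe, 40 °C, reduced pressure (removal of i-PrOH); BHT (cat.), PhMe, 150 °C, sealed tube; then H2O2, aq. NaOH, THF, 0 °C → rt
Reagents that add atoms: hydrogen peroxide, OO
Why: Ester exchange hangs the isopropenylboron unit on the carbinol oxygen, a concerted suprafacial [4+2] cycloaddition then joins the terminal CH2 of the diene to the CH2 of the dienophile and the chain-bearing diene terminus to the boron-bearing carbon, and alkaline peroxide finally replaces C–B by C–OH with retention. The closest known reaction type is the boron-tethered intramolecular Diels–Alder reaction of a dienyl alcohol with an alkenylboronic ester followed by oxidation. The cyclohexene ring closes by the cycloaddition itself, and the temporary 1,2-oxaborolane closes in the same event as a three-atom tether (C–O–B) on the inside (Z) position of the diene terminus, an arrangement from which only the cis-fused bicycle is geometrically possible. The quaternary carbon and the boron-bearing carbon (the later tertiary carbinol) are thus set cis by the tether, and their absolute sense by the (R) carbinol carbon, because A(1,3) strain keeps its hydrogen in the crowded inside position next to the 2-substituted diene carbon and its CH2OTBS group outside, so that the O–B arm can reach only one face of the diene. Regiochemistry is fixed by the tether; besides cis fusion and facial control the step needs cycloaddition to outrun a [1,5]-hydrogen shift of the inside carbinol hydrogen, which the pairing of the electron-rich alkoxy-substituted diene with the electron-poor boron-substituted alkene and the intramolecularity should secure.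

Step 13
Reactants: 26 (1S,2S)-2-[(1R)-2-(TBSO)-1-hydroxyethyl]-4-[(Z)-1-ethoxyprop-1-en-2-yl]-1-methyl-3-[3-(TBSO)propyl]-2-homofarnesylcyclohex-3-en-1-ol
Product: 27 (1S,2S)-2-[(1R)-1,2-dihydroxyethyl]-4-[(Z)-1-ethoxyprop-1-en-2-yl]-3-(3-hydroxypropyl)-1-methyl-2-homofarnesylcyclohex-3-en-1-ol
Conditions: Bu4NF, THF, 0 °C → rt
Reagents that add atoms: none
Why: Fluoride-driven desilylation removes both primary silyl ethers while the enol ether, the alkenes and the tertiary alcohol are inert.

Step 14
Reactants: 27 (1S,2S)-2-[(1R)-1,2-dihydroxyethyl]-4-[(Z)-1-ethoxyprop-1-en-2-yl]-3-(3-hydroxypropyl)-1-methyl-2-homofarnesylcyclohex-3-en-1-ol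
Product: 29 (1S,2S)-4-[(Z)-1-ethoxyprop-1-en-2-yl]-2-(hydroxymethyl)-3-(3-hydroxypropyl)-1-methyl-2-homofarnesylcyclohex-3-en-1-ol, via aldehyde 28 (not isolated)
Conditions: NaIO4, NaHCO3, THF–H2O, 0 °C; then NaBH4, 0 °C
Reagents that add atoms: none
Why: Periodate (Malaprade glycol cleavage) cuts only the vicinal diol and so removes the carbon that carried the temporary stereocentre, and NaBH4 reduces the resulting beta-hydroxy aldehyde at once, before retro-aldol opening can intervene, leaving the quaternary centre untouched.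

Step 15
Reactants: 29 (1S,2S)-4-[(Z)-1-ethoxyprop-1-en-2-yl]-2-(hydroxymethyl)-3-(3-hydroxypropyl)-1-methyl-2-homofarnesylcyclohex-3-en-1-ol
Product: 31 (2Z)-2-[(2R,3S,4S)-4-hydroxy-3-(hydroxymethyl)-2-(3-hydroxypropyl)-4-methyl-3-homofarnesylcyclohexylidene]propanal (target), via deconjugated aldehyde 30 (not isolated)
Conditions: oxalic acid (cat.), THF–H2O, rt; then DBU (0.3 equiv), PhMe, rt → 40 °C
Reagents that add atoms: water, O
Why: Acid hydrolysis of the dienyl ether frees the aldehyde and DBU moves the ring double bond into conjugation through the dienolate (1,3-prototropic shift), creating the ring CH under thermodynamic control: the exocyclic alkene forces the hydroxypropyl group axial, where it is syn-axial to OH in the wanted (R) epimer but to CH3 in the other, and the Z enal places the smaller formyl group beside the substituted ring CH, where it can hydrogen-bond to the neighbouring CH2OH.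

**Compound list**

1 | methyl (2S)-2,3-dihydroxypropanoate | COC(=O)[C@@H](O)CO | starting material
2 | methyl (2S)-3-(TBSO)-2-hydroxypropanoate | COC(=O)[C@@H](O)CO[Si](C)(C)C(C)(C)C | intermediate
3 | methyl (2S)-2-acetoxy-3-(TBSO)propanoate | COC(=O)[C@@H](OC(C)=O)CO[Si](C)(C)C(C)(C)C | intermediate
4 | (5S)-4-hydroxy-5-(TBSO-methyl)furan-2(5H)-one | O=C1C=C(O)[C@H](CO[Si](C)(C)C(C)(C)C)O1 | intermediate
5 | 3-(TBSO)propanal | O=CCCO[Si](C)(C)C(C)(C)C | starting material
6 | (5S)-5-(TBSO-methyl)-3-[3-(TBSO)propylidene]furan-2,4(3H,5H)-dione | O=C1O[C@@H](CO[Si](C)(C)C(C)(C)C)C(=O)C1=CCCO[Si](C)(C)C(C)(C)C | intermediate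
7 | (5S)-4-hydroxy-5-(TBSO-methyl)-3-[3-(TBSO)propyl]furan-2(5H)-one | O=C1C(CCCO[Si](C)(C)C(C)(C)C)=C(O)[C@H](CO[Si](C)(C)C(C)(C)C)O1 | intermediate
8 | (2S)-2-(TBSO-methyl)-5-oxo-4-[3-(TBSO)propyl]-2,5-dihydrofuran-3-yl trifluoromethanesulfonate | O=C1C(CCCO[Si](C)(C)C(C)(C)C)=C(OS(=O)(=O)C(F)(F)F)[C@H](CO[Si](C)(C)C(C)(C)C)O1 | intermediate
9 | (2E,6E)-farnesol | CC(C)=CCC/C(C)=C/CC/C(C)=C/CO | starting material
10 | (2E,6E)-farnesal | CC(C)=CCC/C(C)=C/CC/C(C)=C/C=O | intermediate
11 | (3E,7E)-4,8,12-trimethyltrideca-1,3,7,11-tetraene | CC(C)=CCC/C(C)=C/CC/C(C)=C/C=C | intermediate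
12 | 9-homofarnesyl-9-borabicyclo[3.3.1]nonane | CC(C)=CCC/C(C)=C/CC/C(C)=C/CCB1C2CCCC1CCC2 | intermediate
13 | (5R)-5-(TBSO-methyl)-3-[3-(TBSO)propyl]-4-homofarnesylfuran-2(5H)-one | CC(C)=CCC/C(C)=C/CC/C(C)=C/CCC1=C(CCCO[Si](C)(C)C(C)(C)C)C(=O)O[C@H]1CO[Si](C)(C)C(C)(C)C | intermediate
14 | ethyl prop-1-enyl ether (E/Z mixture) | CCOC=CC | starting material
15 | 1,2-dibromo-1-ethoxypropane | CCOC(Br)C(C)Br | intermediate
16 | (Z)-2-bromo-1-ethoxyprop-1-ene | CCO/C=C(/C)Br | intermediate
17 | [(E)-1-ethoxyprop-1-en-2-yl]lithium | CCO/C=C(/C)[Li] | intermediate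
18 | (5R)-2-[(Z)-1-ethoxyprop-1-en-2-yl]-5-(TBSO-methyl)-3-[3-(TBSO)propyl]-4-homofarnesyl-2,5-dihydrofuran-2-ol (both anomers) | CC(C)=CCC/C(C)=C/CC/C(C)=C/CCC1=C(CCCO[Si](C)(C)C(C)(C)C)C(O)(/C(C)=C\OCC)O[C@H]1CO[Si](C)(C)C(C)(C)C | intermediate
19 | (2R,3Z,6Z)-1-(TBSO)-4-[3-(TBSO)propyl]-7-ethoxy-6-methyl-3-homofarnesyl-5-(trimethylsilylmethyl)hepta-3,6-diene-2,5-diol | CC(C)=CCC/C(C)=C/CC/C(C)=C/CC/C(=C(\CCCO[Si](C)(C)C(C)(C)C)C(O)(C[Si](C)(C)C)/C(C)=C\OCC)[C@@H](O)CO[Si](C)(C)C(C)(C)C | intermediate
20 | (2R,3Z,6Z)-1-(TBSO)-4-[3-(TBSO)propyl]-7-ethoxy-6-methyl-5-methylidene-3-homofarnesylhepta-3,6-dien-2-ol | CC(C)=CCC/C(C)=C/CC/C(C)=C/CC/C(=C(\CCCO[Si](C)(C)C(C)(C)C)C(=C)/C(C)=C\OCC)[C@@H](O)CO[Si](C)(C)C(C)(C)C | intermediate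
21 | prop-1-en-2-ylmagnesium bromide | CC(=C)[Mg]Br | starting material
22 | triisopropyl borate | CC(C)OB(OC(C)C)OC(C)C | starting material
23 | diisopropyl prop-1-en-2-ylboronate | CC(=C)B(OC(C)C)OC(C)C | intermediate
24 | mixed boronic ester of 20: isopropoxy(prop-1-en-2-yl)boryl on the carbinol oxygen | CC(C)=CCC/C(C)=C/CC/C(C)=C/CC/C(=C(\CCCO[Si](C)(C)C(C)(C)C)C(=C)/C(C)=C\OCC)[C@@H](OB(OC(C)C)C(C)=C)CO[Si](C)(C)C(C)(C)C | intermediate
25 | cis-fused cycloadduct: 2-isopropoxy-1,2-oxaborolane on the new cyclohexene, boron on the methyl-bearing ring carbon, ring oxygen on the (R) carbinol carbon | CC(C)=CCC/C(C)=C/CC/C(C)=C/CC[C@@]12C(CCCO[Si](C)(C)C(C)(C)C)=C(/C(C)=C\OCC)CC[C@]1(C)B(OC(C)C)O[C@H]2CO[Si](C)(C)C(C)(C)C | intermediate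
26 | (1S,2S)-2-[(1R)-2-(TBSO)-1-hydroxyethyl]-4-[(Z)-1-ethoxyprop-1-en-2-yl]-1-methyl-3-[3-(TBSO)propyl]-2-homofarnesylcyclohex-3-en-1-ol | CC(C)=CCC/C(C)=C/CC/C(C)=C/CC[C@@]1([C@@H](O)CO[Si](C)(C)C(C)(C)C)C(CCCO[Si](C)(C)C(C)(C)C)=C(/C(C)=C\OCC)CC[C@]1(C)O | intermediate
27 | (1S,2S)-2-[(1R)-1,2-dihydroxyethyl]-4-[(Z)-1-ethoxyprop-1-en-2-yl]-3-(3-hydroxypropyl)-1-methyl-2-homofarnesylcyclohex-3-en-1-ol | CC(C)=CCC/C(C)=C/CC/C(C)=C/CC[C@@]1([C@@H](O)CO)C(CCCO)=C(/C(C)=C\OCC)CC[C@]1(C)O | intermediate
28 | (1R,6S)-3-[(Z)-1-ethoxyprop-1-en-2-yl]-6-hydroxy-2-(3-hydroxypropyl)-6-methyl-1-homofarnesylcyclohex-2-ene-1-carbaldehyde | CC(C)=CCC/C(C)=C/CC/C(C)=C/CC[C@@]1(C=O)C(CCCO)=C(/C(C)=C\OCC)CC[C@]1(C)O | intermediate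
29 | (1S,2S)-4-[(Z)-1-ethoxyprop-1-en-2-yl]-2-(hydroxymethyl)-3-(3-hydroxypropyl)-1-methyl-2-homofarnesylcyclohex-3-en-1-ol | CC(C)=CCC/C(C)=C/CC/C(C)=C/CC[C@@]1(CO)C(CCCO)=C(/C(C)=C\OCC)CC[C@]1(C)O | intermediate
30 | 2-[(3S,4S)-4-hydroxy-3-(hydroxymethyl)-2-(3-hydroxypropyl)-4-methyl-3-homofarnesylcyclohex-1-en-1-yl]propanal (both epimers at the formyl-bearing carbon) | CC(C)=CCC/C(C)=C/CC/C(C)=C/CC[C@@]1(CO)C(CCCO)=C(C(C)C=O)CC[C@]1(C)O | intermediate
31 | (2Z)-2-[(2R,3S,4S)-4-hydroxy-3-(hydroxymethyl)-2-(3-hydroxypropyl)-4-methyl-3-homofarnesylcyclohexylidene]propanal (CNP0284886.1) | CC(C)=CCC/C(C)=C/CC/C(C)=C/CC[C@@]1(CO)[C@H](CCCO)/C(=C(/C)C=O)CC[C@]1(C)O | target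

**Step count and risks**

Total steps: 15. Longest linear sequence: 11 steps (1, 2, 3, 4, 5, 8, 10, 12, 13, 14, 15).

Steps most likely to fail:

Step 12. The boronic ester may be too weak a dienophile for the twisted, fully substituted diene terminus. At the temperature then needed, a [1,5]-hydrogen shift of the inside carbinol hydrogen or thermal breakdown of the polyene could overtake cycloaddition. The fallback replaces the neutral boronic ester by a much more electron-poor haloborane dienophile, reached through B–Cl chemistry, so that the cycloaddition can run near room temperature. It sets out from 20 and 23. Treatment of 23 with BCl3 (2 equiv, hexane, −78 → 0 °C) should give dichloro(prop-1-en-2-yl)borane F1. The lithium alkoxide of 20 (n-BuLi, THF, −78 °C) should displace one chloride to give the alkoxy(chloro)(prop-1-en-2-yl)borane F2. Warming to 25–60 °C should give the B-chloro oxaborolane cycloadduct F3 under the same tether and stereocontrol. The H2O2/NaOH work-up of step 12 then returns the route at 26.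

Step 15. The base equilibration may stop at an unfavourable mixture, through E/Z scrambling of the tetrasubstituted enal and incomplete epimer preference at the ring CH. The fallback drains the wanted geometry through a temporary ring instead of relying on the position of the equilibrium. It sets out from 29. After the same acid hydrolysis, the aldehyde mixture is stirred with MnO2 and DBU (cat.) in CH2Cl2. Only the Z enal can close an allylic lactol onto the neighbouring CH2OH, and MnO2 should oxidise that lactol, but not the saturated primary alcohol, to the bridged seven-membered unsaturated lactone F4, while DBU keeps converting E into Z. Reduction with i-Bu2AlH (CH2Cl2, −78 °C) should give the lactol, the ring tautomer of the hydroxy enal, and so returns the route at 31.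

Step 10. The vinyllithium may deprotonate the gamma position of the butenolide or add twice, and the lactol may lose water to a furan before the second addition. The fallback opens the lactone first so that the ketone is made by a single controlled addition. It sets out from 13. MeNH(OMe)·HCl and Me3Al (CH2Cl2, 0 °C → rt) should give the (Z)-hydroxy Weinreb amide F5, which is silylated in the same flask (Me3SiCl, imidazole) to the trimethylsilyl ether F6. One addition of 17 (THF, −78 °C) through the chelated tetrahedral intermediate should give the dienone F7. Methylenation with Cp2TiMe2 (PhMe, 65 °C) should give the silylated triene F8. K2CO3 in MeOH (0 °C) removes the trimethylsilyl group and returns the route at 20.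

Further compounds
F1 | step 12 | dichloro(prop-1-en-2-yl)borane | CC(=C)B(Cl)Cl
F2 | step 12 | alkoxy(chloro)(prop-1-en-2-yl)borane of 20 (B on the carbinol oxygen) | CC(C)=CCC/C(C)=C/CC/C(C)=C/CC/C(=C(\CCCO[Si](C)(C)C(C)(C)C)C(=C)/C(C)=C\OCC)[C@@H](OB(Cl)C(C)=C)CO[Si](C)(C)C(C)(C)C
F3 | step 12 | B-chloro analogue of cycloadduct 25 (cis-fused 2-chloro-1,2-oxaborolane) | CC(C)=CCC/C(C)=C/CC/C(C)=C/CC[C@@]12C(CCCO[Si](C)(C)C(C)(C)C)=C(/C(C)=C\OCC)CC[C@]1(C)B(Cl)O[C@H]2CO[Si](C)(C)C(C)(C)C
F4 | step 15 | bridged seven-membered unsaturated lactone between the CH2OH oxygen and the former formyl carbon of 31 | CC(C)=CCC/C(C)=C/CC/C(C)=C/CC[C@]12COC(=O)C(C)=C(CC[C@]1(C)O)[C@H]2CCCO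
F5 | step 10 | (Z)-hydroxy Weinreb amide from ring-opening of 13 | CC(C)=CCC/C(C)=C/CC/C(C)=C/CC/C(=C(\CCCO[Si](C)(C)C(C)(C)C)C(=O)N(C)OC)[C@@H](O)CO[Si](C)(C)C(C)(C)C
F6 | step 10 | trimethylsilyl ether of F5 | CC(C)=CCC/C(C)=C/CC/C(C)=C/CC/C(=C(\CCCO[Si](C)(C)C(C)(C)C)C(=O)N(C)OC)[C@@H](O[Si](C)(C)C)CO[Si](C)(C)C(C)(C)C
F7 | step 10 | cross-conjugated dienone from F6 and 17 | CC(C)=CCC/C(C)=C/CC/C(C)=C/CC/C(=C(\CCCO[Si](C)(C)C(C)(C)C)C(=O)/C(C)=C\OCC)[C@@H](O[Si](C)(C)C)CO[Si](C)(C)C(C)(C)C
F8 | step 10 | trimethylsilyl ether of 20 | CC(C)=CCC/C(C)=C/CC/C(C)=C/CC/C(=C(\CCCO[Si](C)(C)C(C)(C)C)C(=C)/C(C)=C\OCC)[C@@H](O[Si](C)(C)C)CO[Si](C)(C)C(C)(C)C
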